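## Retrosynthetic overview

1. The target is a (3R)-isoflavanone. Rings A and B are bought as aromatic rings (2,4-dihydroxyacetophenone and pyrogallol) and elaborated; ring C is formed last, by closure of the O1–C2 bond.
2. Enabling feature: O1(on C8a)–C2H2–C3H(aryl)–C4(=O) is a β-aryloxy ketone whose only stereocentre, C3, is α to the C4 carbonyl. Retro-oxa-Michael therefore opens ring C to an achiral 2-aryl-1-(2-hydroxyaryl)prop-2-en-1-one in which C3 is sp2 and the ring-A phenol sits ortho to the acyl group. The forward 6-endo closure onto C2 creates an enol at C3/C4 that a chiral bifunctional catalyst should protonate enantioselectively.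
3. The enone comes from a deoxybenzoin by α-methylenation (this installs C2). The deoxybenzoin comes from Pd-catalysed α-arylation of the ring-A acetophenone with a ring-B aryl bromide (C3–C1' bond).
4. The ring-B bromide comes from pyrogallol: catechol ketal, para-bromination, O-prenylation and aromatic Claisen rearrangement (1,1-dimethylallyl group ortho to O4'; the bromine blocks the para position and later serves as the coupling handle), O-methylation, then ketal-to-silyl exchange.
5. The silyl ethers on O7, O2' and O3' are removed last with buffered fluoride, so that C3 is never exposed to base.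

Key step: step 13

Assumption: one of the two pseudoenantiomeric cinchona squaramides is taken to give the (R) configuration at C3; it is chosen by trial.

## Route

Step 1
Reactants: 1 pyrogallol (benzene-1,2,3-triol)
Product: 2 2,2-diphenyl-1,3-benzodioxol-4-ol
Conditions: Ph2CCl2 (1.05 equiv), neat, 165 °C, 30 min
Reagents that add atoms: dichlorodiphenylmethane ClC(Cl)(c1ccccc1)c1ccccc1
Why: Ketalisation of a catechol with a gem-dichloride closes the five-membered dioxole on two vicinal hydroxyls and leaves the third free; both adjacent pairs of pyrogallol give the same product.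

Step 2
Reactants: 2 2,2-diphenyl-1,3-benzodioxol-4-ol
Product: 3 7-bromo-2,2-diphenyl-1,3-benzodioxol-4-ol
Conditions: NBS (1.0 equiv), MeCN, −20 → 0 °C
Reagents that add atoms: N-bromosuccinimide O=C1CCC(=O)N1Br
Why: Electrophilic aromatic bromination should go para to the free phenol, the strongest donor, with one equivalent at low temperature holding mono-substitution; the bromine later blocks the para position in the Claisen step and is the cross-coupling handle.

Step 3
Reactants: 3 7-bromo-2,2-diphenyl-1,3-benzodioxol-4-ol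
Product: 4 7-bromo-4-[(3-methylbut-2-en-1-yl)oxy]-2,2-diphenyl-1,3-benzodioxole
Conditions: prenyl bromide, K2CO3, acetone, reflux
Reagents that add atoms: 1-bromo-3-methylbut-2-ene CC(C)=CCBr
Why: Williamson etherification of the phenoxide with a primary allylic bromide should give the O-prenyl ether cleanly.

Step 4
Reactants: 4 7-bromo-4-[(3-methylbut-2-en-1-yl)oxy]-2,2-diphenyl-1,3-benzodioxole
Product: 6 7-bromo-5-(2-methylbut-3-en-2-yl)-2,2-diphenyl-1,3-benzodioxol-4-ol, via ortho-dienone 5 (not isolated)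
Conditions: PhNEt2, 190 °C, sealed tube, Ar
Reagents that add atoms: none
Why: The aromatic Claisen rearrangement ([3,3]-sigmatropic shift with allyl inversion) should deliver the 1,1-dimethylallyl group to C5, the only free ortho carbon, because the other ortho carbon carries oxygen and the para carbon carries bromine; the dienone then tautomerises to the phenol.

Step 5
Reactants: 6 7-bromo-5-(2-methylbut-3-en-2-yl)-2,2-diphenyl-1,3-benzodioxol-4-ol
Product: 7 7-bromo-4-methoxy-5-(2-methylbut-3-en-2-yl)-2,2-diphenyl-1,3-benzodioxole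
Conditions: MeI, K2CO3, DMF, 40 °C
Reagents that add atoms: iodomethane CI
Why: Williamson O-methylation of the only free phenol fixes the methyl ether next to the 1,1-dimethylallyl group.

Step 6
Reactants: 7 7-bromo-4-methoxy-5-(2-methylbut-3-en-2-yl)-2,2-diphenyl-1,3-benzodioxole
Product: 8 3-bromo-6-methoxy-5-(2-methylbut-3-en-2-yl)benzene-1,2-diol
Conditions: AcOH/H2O (4:1), 100 °C, Ar
Reagents that add atoms: none
Why: Acid hydrolysis of the diphenylmethylene ketal (stabilised diarylcarbenium) frees the catechol under conditions too weakly acidic to protonate the monosubstituted alkene.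

Step 7
Reactants: 8 3-bromo-6-methoxy-5-(2-methylbut-3-en-2-yl)benzene-1,2-diol
Product: 9 {[3-bromo-6-methoxy-5-(2-methylbut-3-en-2-yl)-1,2-phenylene]bis(oxy)}bis[tert-butyl(dimethyl)silane]
Conditions: TBSOTf, 2,6-lutidine, CH2Cl2, 0 °C → rt
Reagents that add atoms: tert-butyldimethylsilyl trifluoromethanesulfonate CC(C)(C)[Si](C)(C)OS(=O)(=O)C(F)(F)F
Why: Silylation with the reactive silyl triflate should cap both hindered catechol oxygens with groups that are removable at the end by fluoride without base.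

Step 8
Reactants: 10 1-(2,4-dihydroxyphenyl)ethan-1-one
Product: 11 1-[2-hydroxy-4-(triisopropylsilyloxy)phenyl]ethan-1-one
Conditions: TIPSCl, imidazole, CH2Cl2, 0 °C → rt
Reagents that add atoms: triisopropylsilyl chloride CC(C)[Si](Cl)(C(C)C)C(C)C
Why: Selective silylation of the 4-hydroxyl is expected because the 2-hydroxyl is tied up in the hydrogen bond to the acetyl oxygen.

Step 9
Reactants: 11 1-[2-hydroxy-4-(triisopropylsilyloxy)phenyl]ethan-1-one
Product: 12 1-[2-(4-methoxybenzyloxy)-4-(triisopropylsilyloxy)phenyl]ethan-1-one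
Conditions: PMBCl, K2CO3, n-Bu4NI (cat.), DMF, rt → 40 °C
Reagents that add atoms: 4-methoxybenzyl chloride COc1ccc(CCl)cc1
Why: Williamson etherification masks the chelated phenol as a PMB ether that is later removable oxidatively, orthogonal to the silyl ethers.

Step 10
Reactants: 12 1-[2-(4-methoxybenzyloxy)-4-(triisopropylsilyloxy)phenyl]ethan-1-one; 9 {[3-bromo-6-methoxy-5-(2-methylbut-3-en-2-yl)-1,2-phenylene]bis(oxy)}bis[tert-butyl(dimethyl)silane]
Product: 13 2-[2,3-bis(tert-butyldimethylsilyloxy)-4-methoxy-5-(2-methylbut-3-en-2-yl)phenyl]-1-[2-(4-methoxybenzyloxy)-4-(triisopropylsilyloxy)phenyl]ethan-1-one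
Conditions: Pd2(dba)3 (2.5 mol %), 2-dicyclohexylphosphino-2'-methylbiphenyl (6 mol %), K3PO4, toluene, 85 °C
Reagents that add atoms: none
Why: Palladium-catalysed α-arylation of a methyl ketone enolate (Buchwald–Hartwig type) with a bulky electron-rich phosphine and the mild phosphate base should give the mono-arylated deoxybenzoin while sparing the aryl silyl ethers.

Step 11
Reactants: 13 2-[2,3-bis(tert-butyldimethylsilyloxy)-4-methoxy-5-(2-methylbut-3-en-2-yl)phenyl]-1-[2-(4-methoxybenzyloxy)-4-(triisopropylsilyloxy)phenyl]ethan-1-one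
Product: 15 2-[2,3-bis(tert-butyldimethylsilyloxy)-4-methoxy-5-(2-methylbut-3-en-2-yl)phenyl]-1-[2-(4-methoxybenzyloxy)-4-(triisopropylsilyloxy)phenyl]prop-2-en-1-one, via Mannich base 14 (not isolated)
Conditions: (Me2N)2CH2, Ac2O, DMF, 25 → 60 °C
Reagents that add atoms: bis(dimethylamino)methane CN(C)CN(C)C
Why: Mannich-type α-methylenation, in which the iminium ion formed from the aminal and acetic anhydride aminomethylates the doubly benzylic methylene and the acetylated Mannich base eliminates, should install the C2 carbon as a terminal alkene.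

Step 12
Reactants: 15 2-[2,3-bis(tert-butyldimethylsilyloxy)-4-methoxy-5-(2-methylbut-3-en-2-yl)phenyl]-1-[2-(4-methoxybenzyloxy)-4-(triisopropylsilyloxy)phenyl]prop-2-en-1-one
Product: 16 2-[2,3-bis(tert-butyldimethylsilyloxy)-4-methoxy-5-(2-methylbut-3-en-2-yl)phenyl]-1-[2-hydroxy-4-(triisopropylsilyloxy)phenyl]prop-2-en-1-one
Conditions: DDQ, CH2Cl2/pH 7 buffer (10:1), 0 °C → rt; rapid filtration, used at once
Reagents that add atoms: none
Why: Oxidative cleavage of the PMB ether by DDQ frees the ring-A phenol under neutral conditions, so the hydrogen-bonded phenol-enone should survive without premature cyclisation.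

Step 13
Reactants: 16 2-[2,3-bis(tert-butyldimethylsilyloxy)-4-methoxy-5-(2-methylbut-3-en-2-yl)phenyl]-1-[2-hydroxy-4-(triisopropylsilyloxy)phenyl]prop-2-en-1-one
Product: 18 (3R)-3-[2,3-bis(tert-butyldimethylsilyloxy)-4-methoxy-5-(2-methylbut-3-en-2-yl)phenyl]-7-(triisopropylsilyloxy)-2,3-dihydro-4H-chromen-4-one, via enol 17 (not isolated)
Conditions: quinine- or quinidine-derived 3,5-bis(trifluoromethyl)phenyl squaramide (10 mol %, pseudoenantiomer giving 3R), toluene, −40 °C; AcOH quench, silica filtration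
Reagents that add atoms: none
Why: Proposed new method: the quinuclidine nitrogen of the bifunctional catalyst activates the ring-A phenol while the squaramide N–H pair binds the C4 carbonyl, the phenol oxygen adds to the unsubstituted C2 terminus of the α-aryl enone, and the catalyst-bound enol 17 is then protonated at C3 by the adjacent chiral quinuclidinium N–H. The closest known reaction types are the cinchona thiourea- and squaramide-catalysed intramolecular oxa-Michael cyclisations of 2-hydroxyaryl enones to chromanones, and the sulfa-Michael addition with enantioselective protonation of α-substituted acrylates and enones by the same catalysts; their union on an α-aryl vinyl ketone with a phenol nucleophile is the new element. Ring C closes in the 6-endo-trig mode, O1 attacking C2. The single new stereocentre, C3, is set in the protonation step by the catalyst alone, the proton being delivered to the enol face held against the quinuclidinium in the ion pair. The step needs catalysed protonation to outrun uncatalysed cyclisation and product racemisation: the O–H···O=C hydrogen bond of 16 holds the phenol away from C2 until the catalyst engages it, low temperature and a non-polar solvent suppress the background path, the ortho-silyloxy group of ring B twists the C3 aryl out of the enol plane so that re-enolisation of 18 by the weak amine is slow, and the silylated ring-B oxygens cannot compete as nucleophiles.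

Step 14
Reactants: 18 (3R)-3-[2,3-bis(tert-butyldimethylsilyloxy)-4-methoxy-5-(2-methylbut-3-en-2-yl)phenyl]-7-(triisopropylsilyloxy)-2,3-dihydro-4H-chromen-4-one
Product: 19 (3R)-3-[2,3-dihydroxy-4-methoxy-5-(2-methylbut-3-en-2-yl)phenyl]-7-hydroxy-2,3-dihydro-4H-chromen-4-one
Conditions: HF·pyridine, pyridine, THF, 0 °C → rt, Ar
Reagents that add atoms: none
Why: Fluoride-mediated cleavage of the three aryl silyl ethers in a buffered, non-basic medium should release the phenols without enolising C3 and without touching the terminal alkene.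

## Compound list

1 | pyrogallol (benzene-1,2,3-triol) | Oc1cccc(O)c1O | starting material
2 | 2,2-diphenyl-1,3-benzodioxol-4-ol | Oc1cccc2c1OC(c1ccccc1)(c1ccccc1)O2 | intermediate
3 | 7-bromo-2,2-diphenyl-1,3-benzodioxol-4-ol | Oc1ccc(Br)c2c1OC(c1ccccc1)(c1ccccc1)O2 | intermediate
4 | 7-bromo-4-[(3-methylbut-2-en-1-yl)oxy]-2,2-diphenyl-1,3-benzodioxole | CC(C)=CCOc1ccc(Br)c2c1OC(c1ccccc1)(c1ccccc1)O2 | intermediate
5 | 7-bromo-5-(2-methylbut-3-en-2-yl)-2,2-diphenyl-1,3-benzodioxol-4(5H)-one (ortho-dienone) | O=C1C(C(C)(C)C=C)C=C(Br)C2=C1OC(c1ccccc1)(c1ccccc1)O2 | intermediate (not isolated)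
6 | 7-bromo-5-(2-methylbut-3-en-2-yl)-2,2-diphenyl-1,3-benzodioxol-4-ol | Oc1c(C(C)(C)C=C)cc(Br)c2c1OC(c1ccccc1)(c1ccccc1)O2 | intermediate
7 | 7-bromo-4-methoxy-5-(2-methylbut-3-en-2-yl)-2,2-diphenyl-1,3-benzodioxole | COc1c(C(C)(C)C=C)cc(Br)c2c1OC(c1ccccc1)(c1ccccc1)O2 | intermediate
8 | 3-bromo-6-methoxy-5-(2-methylbut-3-en-2-yl)benzene-1,2-diol | COc1c(C(C)(C)C=C)cc(Br)c(O)c1O | intermediate
9 | {[3-bromo-6-methoxy-5-(2-methylbut-3-en-2-yl)-1,2-phenylene]bis(oxy)}bis[tert-butyl(dimethyl)silane] | COc1c(C(C)(C)C=C)cc(Br)c(O[Si](C)(C)C(C)(C)C)c1O[Si](C)(C)C(C)(C)C | intermediate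
10 | 1-(2,4-dihydroxyphenyl)ethan-1-one | CC(=O)c1ccc(O)cc1O | starting material
11 | 1-[2-hydroxy-4-(triisopropylsilyloxy)phenyl]ethan-1-one | CC(=O)c1ccc(O[Si](C(C)C)(C(C)C)C(C)C)cc1O | intermediate
12 | 1-[2-(4-methoxybenzyloxy)-4-(triisopropylsilyloxy)phenyl]ethan-1-one | CC(=O)c1ccc(O[Si](C(C)C)(C(C)C)C(C)C)cc1OCc1ccc(OC)cc1 | intermediate
13 | 2-[2,3-bis(tert-butyldimethylsilyloxy)-4-methoxy-5-(2-methylbut-3-en-2-yl)phenyl]-1-[2-(4-methoxybenzyloxy)-4-(triisopropylsilyloxy)phenyl]ethan-1-one | COc1c(C(C)(C)C=C)cc(CC(=O)c2ccc(O[Si](C(C)C)(C(C)C)C(C)C)cc2OCc2ccc(OC)cc2)c(O[Si](C)(C)C(C)(C)C)c1O[Si](C)(C)C(C)(C)C | intermediate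
14 | 2-[2,3-bis(tert-butyldimethylsilyloxy)-4-methoxy-5-(2-methylbut-3-en-2-yl)phenyl]-3-(dimethylamino)-1-[2-(4-methoxybenzyloxy)-4-(triisopropylsilyloxy)phenyl]propan-1-one (Mannich base) | COc1c(C(C)(C)C=C)cc(C(CN(C)C)C(=O)c2ccc(O[Si](C(C)C)(C(C)C)C(C)C)cc2OCc2ccc(OC)cc2)c(O[Si](C)(C)C(C)(C)C)c1O[Si](C)(C)C(C)(C)C | intermediate (not isolated)
15 | 2-[2,3-bis(tert-butyldimethylsilyloxy)-4-methoxy-5-(2-methylbut-3-en-2-yl)phenyl]-1-[2-(4-methoxybenzyloxy)-4-(triisopropylsilyloxy)phenyl]prop-2-en-1-one | COc1c(C(C)(C)C=C)cc(C(=C)C(=O)c2ccc(O[Si](C(C)C)(C(C)C)C(C)C)cc2OCc2ccc(OC)cc2)c(O[Si](C)(C)C(C)(C)C)c1O[Si](C)(C)C(C)(C)C | intermediate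
16 | 2-[2,3-bis(tert-butyldimethylsilyloxy)-4-methoxy-5-(2-methylbut-3-en-2-yl)phenyl]-1-[2-hydroxy-4-(triisopropylsilyloxy)phenyl]prop-2-en-1-one | COc1c(C(C)(C)C=C)cc(C(=C)C(=O)c2ccc(O[Si](C(C)C)(C(C)C)C(C)C)cc2O)c(O[Si](C)(C)C(C)(C)C)c1O[Si](C)(C)C(C)(C)C | intermediate
17 | 3-[2,3-bis(tert-butyldimethylsilyloxy)-4-methoxy-5-(2-methylbut-3-en-2-yl)phenyl]-7-(triisopropylsilyloxy)-2H-chromen-4-ol (enol) | COc1c(C(C)(C)C=C)cc(C2=C(O)c3ccc(O[Si](C(C)C)(C(C)C)C(C)C)cc3OC2)c(O[Si](C)(C)C(C)(C)C)c1O[Si](C)(C)C(C)(C)C | intermediate (not isolated)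
18 | (3R)-3-[2,3-bis(tert-butyldimethylsilyloxy)-4-methoxy-5-(2-methylbut-3-en-2-yl)phenyl]-7-(triisopropylsilyloxy)-2,3-dihydro-4H-chromen-4-one | C=CC(C)(C)c1cc([C@@H]2COc3cc(O[Si](C(C)C)(C(C)C)C(C)C)ccc3C2=O)c(O[Si](C)(C)C(C)(C)C)c(O[Si](C)(C)C(C)(C)C)c1OC | intermediate
19 | (3R)-3-[2,3-dihydroxy-4-methoxy-5-(2-methylbut-3-en-2-yl)phenyl]-7-hydroxy-2,3-dihydro-4H-chromen-4-one | C=CC(C)(C)c1cc([C@@H]2COc3cc(O)ccc3C2=O)c(O)c(O)c1OC | target

## Step count and risks

Total step count: 14. Longest linear sequence: 12 steps (steps 1–7, then 10–14, from pyrogallol); the ring-A branch is steps 8–9.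

Steps most likely to fail:

1. Step 13 (Proposed new method). The protonation of enol 17 may show poor facial selectivity, uncatalysed cyclisation of 16 may compete, or the product may lose enantiopurity by re-enolisation under the amine catalyst. The fallback uses known chemistry, sets out from 16 and returns at 18. Compound 16 is cyclised with catalytic Et3N in CH2Cl2 to the racemic 3-aryl-7-(triisopropylsilyloxy)chroman-4-one F1. F1 is then subjected to asymmetric transfer hydrogenation with dynamic kinetic resolution (RuCl[(R,R)-TsDPEN](p-cymene), HCO2H/Et3N, EtOAc, rt); C3 epimerises under the amine and the fast-reacting enantiomer is reduced, which should give the (3R,4R)-cis-3-arylchroman-4-ol F2. Oxidation of the benzylic alcohol of F2 with Dess–Martin periodinane (CH2Cl2, 0 °C) should return ketone 18 without touching C3.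

2. Step 4. The Claisen rearrangement may be diverted by thermal cyclisation of the new phenol onto the adjacent alkene, by further (abnormal) rearrangement of the 1,1-dimethylallyl group, or by loss of the prenyl group. The fallback sets out from 3 and returns at 7, and installs the side chain by cross-coupling instead of a sigmatropic shift. Phenol 3 is iodinated at the only free ortho position (NIS, TsOH cat., MeCN) to give 7-bromo-5-iodo-2,2-diphenyl-1,3-benzodioxol-4-ol F3. F3 is methylated (MeI, K2CO3, DMF) to 7-bromo-5-iodo-4-methoxy-2,2-diphenyl-1,3-benzodioxole F4. A γ-selective allyl–aryl Suzuki–Miyaura coupling at the more reactive C–I bond (3-methylbut-2-en-1-ylboronic acid pinacol ester, Pd(OAc)2, 1,1'-bis(di-tert-butylphosphino)ferrocene, aqueous K3PO4, THF, 50 °C) should then give 7 directly.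

3. Step 10. Oxidative addition into the hindered, electron-rich bromide 9 may be slow, so that protodebromination or loss of aryl silyl groups takes over. The fallback sets out from 9 and 12 and returns at 13, with the coupling polarity reversed. Bromide 9 is converted by Miyaura borylation (B2pin2, Pd(dppf)Cl2, KOAc, dioxane, 80 °C) into the aryl pinacol boronate F5. Ketone 12 is converted through its trimethylsilyl enol ether (LiHMDS, TMSCl; then NBS, THF, −78 °C) into the 2-bromo ketone F6. Suzuki–Miyaura coupling of F5 with F6 (Pd(OAc)2, P(o-tol)3, K3PO4, toluene, 60 °C) should give deoxybenzoin 13.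

Further compounds
F1 | step 13 | racemic 3-[2,3-bis(tert-butyldimethylsilyloxy)-4-methoxy-5-(2-methylbut-3-en-2-yl)phenyl]-7-(triisopropylsilyloxy)-2,3-dihydro-4H-chromen-4-one | C=CC(C)(C)c1cc(C2COc3cc(O[Si](C(C)C)(C(C)C)C(C)C)ccc3C2=O)c(O[Si](C)(C)C(C)(C)C)c(O[Si](C)(C)C(C)(C)C)c1OC
F2 | step 13 | (3R,4R)-3-[2,3-bis(tert-butyldimethylsilyloxy)-4-methoxy-5-(2-methylbut-3-en-2-yl)phenyl]-7-(triisopropylsilyloxy)-3,4-dihydro-2H-chromen-4-ol | C=CC(C)(C)c1cc([C@@H]2COc3cc(O[Si](C(C)C)(C(C)C)C(C)C)ccc3[C@@H]2O)c(O[Si](C)(C)C(C)(C)C)c(O[Si](C)(C)C(C)(C)C)c1OC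
F3 | step 4 | 7-bromo-5-iodo-2,2-diphenyl-1,3-benzodioxol-4-ol | Oc1c(I)cc(Br)c2c1OC(c1ccccc1)(c1ccccc1)O2
F4 | step 4 | 7-bromo-5-iodo-4-methoxy-2,2-diphenyl-1,3-benzodioxole | COc1c(I)cc(Br)c2c1OC(c1ccccc1)(c1ccccc1)O2
F5 | step 10 | 2-[2,3-bis(tert-butyldimethylsilyloxy)-4-methoxy-5-(2-methylbut-3-en-2-yl)phenyl]-4,4,5,5-tetramethyl-1,3,2-dioxaborolane | COc1c(C(C)(C)C=C)cc(B2OC(C)(C)C(C)(C)O2)c(O[Si](C)(C)C(C)(C)C)c1O[Si](C)(C)C(C)(C)C
F6 | step 10 | 2-bromo-1-[2-(4-methoxybenzyloxy)-4-(triisopropylsilyloxy)phenyl]ethan-1-one | BrCC(=O)c1ccc(O[Si](C(C)C)(C(C)C)C(C)C)cc1OCc1ccc(OC)cc1
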